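## Structural features

The target is a flavone. Benzene ring A is fused along C4a–C8a to 4-pyranone ring C (O1, C2, C3, C4), and aryl ring B is attached to C2 by a single C–C bond. There is no stereocentre, no stereogenic axis and no configurable double bond, so the problem is purely constitutional. Ring A is hexasubstituted: C4a carries the C4 carbonyl, and C5, C6, C7, C8 and C8a carry five contiguous oxygens in three states (free OH at C5 and C6, OMe at C7 and C8, ring oxygen O1 at C8a). Ring B is an isovanilloid unit, with 3'-OH next to 4'-OMe.

There are three fragile points: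
- The 5,6-catechol and the para pair O6/O1 make ring A easy to oxidise to quinones.
- Methyl ethers next to a free hydroxyl are open to neighbour-assisted Lewis acid cleavage.
- Once O5 is free, the 5-OH/C4=O pair lets ring C open and re-close on the other ortho oxygen (Wessely–Moser rearrangement).

The real difficulty is the regiodefined oxygen pattern of ring A. Stepwise substitution of an electron-rich benzene cannot set this pattern with control.

The key step exploits the array C6(OH)–C7(OMe)–C8(OMe)–C8a(O1). These are four contiguous oxygenated carbons, the inner two methylated and the outer two para to each other. This is the constitution of dimethyl squarate 3 after a two-carbon ring expansion. The remaining atoms, C4a (acyl) and C5 (oxygen), are the α- and β-carbons of a β-methoxy enone.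

## Logic of the disconnections

**13 to 12.**
- Bonds: O5–CH3 and O3'–CH2Ph are put back.
- Reason: O5 must be blocked while ring C is closed, so that only the oxygen at C8a can reach C2. The peri methyl ether is the one ether that chelation to the C4 carbonyl allows to be removed selectively. The benzyl group carries the ring B phenol through strong base.
- Gain: both groups fall to one reagent in one step.
- Demand: the ethers at C7, C8 and C4' must stay.

**12 to 8 and 10.**
- Bonds: O1–C2 and C2–C3.
- Reason: this separates ring B with C2 from ring A, which keeps C4 and C3 as an acetyl group.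
- Gain: two fragments of similar size, one of them trivial.
- Demand: the enolate carbon of 8 must be acylated in the presence of two phenoxides. Ring closure needs no control, because O5 is methylated.

**8 to 5 (key).**
- Bonds: the C5–C6 bond of ring A is cut and a C6–C8a bond is drawn in its place. C6, C7, C8 and C8a contract to a four-membered ring, and C4a=C5 becomes a side-chain alkene.
- Reason: 8 and 5 are isomers. In 5 every oxygen is already at its final carbon and in its final state.
- Gain: a hexasubstituted benzene with five differentiated oxygens is traded for a compound that falls, in the next cut, into a symmetric four-carbon piece and a four-carbon enone.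
- Demand: the ring opening must turn the alkenyl group inward. The closure must outrun bimolecular capture of the ketene. Oxygen must be kept out.
- In one sentence: ring A is made by heating 5, whose four-membered ring opens to a ketene and re-closes on the pendant alkene. That sentence does not fit the customary route, in which ring A is bought as a benzene and only ring C is made.

**5 to 2 and 3.**
- Bond: C4a–C8a.
- Reason: C8a is one of two equivalent carbonyl carbons of 3, so the addition has no regiochemical issue. C4a is the α-carbon of the enone, where a halogen gives access to the carbanion.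
- Rejected alternative: an anion at C5 adding to the future C6 would place the acetyl group cis to a tertiary alkoxide and invite lactol formation. It would also need a masked ketone.
- Gain: two small achiral pieces.
- Demand: metalation must tolerate the methyl ketone, and addition must be 1,2 rather than conjugate.

**2 to 1.**
- Bond: C3–I of the enone (the future C4a).
- Reason: C3 is the nucleophilic carbon of the enol ether.
- Gain: a commercial enone.
- Demand: monoiodination at C3 only.

**10 to 9.**
- Bond: C–Cl.
- Reason and gain: activation of a catalogue acid.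
- Demand: none beyond dryness.

## Other disconnections considered

**Alternative 1:** This is the first that comes to mind. Cut O1–C2 and C2=C3 and buy ring A as a benzene.
- Forward route: Claisen–Schmidt condensation of a fully methylated ring A acetophenone with the ring B aldehyde gives chalcone A1. Iodine/DMSO oxidative cyclisation gives tetramethoxyflavone A2. Demethylation at O5 and O6 follows.
- Grounds against it: the acetophenone half must be assembled by stepwise oxygenation of an arene (acylation, persulfate or Dakin-type hydroxylation, methylation), and none of these steps lowers the complexity of ring A.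
- The end game must free O5 and O6 while O7, O8 and O4' stay methylated. O5 is secured by chelation. O6 is secured only by a neighbour effect, which also operates at O4' once O3' is free.
- The chosen plan never methylates O6.

**Alternative 2:** Cut C4a–C5 and C8–C8a, so that ring A is annulated onto a preformed ring B–ring C unit.
- Forward route: pyranone A3 is lithiated next to its ring oxygen and added to 3. The alkoxide is methylated to give cyclobutenone A4. Thermal ring expansion onto the pyranone double bond gives flavone A5.
- Merits: the closure is polarity-matched, and the route is one step shorter on paper.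
- Grounds against it: the four carbons of 3 become C5 to C8, so its two methoxy groups land on C6 and C7 instead of C7 and C8. The route must then end either in a cleavage of O6–CH3 beside three other methyl ethers or in a Wessely–Moser equilibration. Nothing in the structure secures either.
- The lithiation must also choose between two acidic ring positions of A3.

**Alternative 3:** Cut C4–C4a and O1–C8a, so that two neighbouring substituents are put on an aryne at once.
- Forward route: fluoride sets free tetraalkoxybenzyne A7 from silyl triflate A6. A7 undergoes a [4+2] cycloaddition with aroylketene A9, released by heating dioxinone A8.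
- Grounds against it: the triple bond of A7 is flanked by an alkoxy group on each side (at C5 and at C8). The inductive distortion that normally steers addition cancels, so the two orientations of the unsymmetrical ketene have no bias.
- A6 is itself a hexasubstituted benzene and harder to make than ring A.
- The ketene C=C bond offers a competing [2+2] path.

Key step: step 3

Assumption: 1, 3 and 9 are taken as catalogue compounds, and 5 is made and used as the racemate because its single stereocentre is erased in step 3.

## Steps

Step 1
Reactants: 1 (3E)-4-methoxybut-3-en-2-one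
Product: 2 (3Z)-3-iodo-4-methoxybut-3-en-2-one
Conditions: NIS, AcOH, CH2Cl2, rt, dark; then Et3N, rt
Reagents that add atoms: N-iodosuccinimide, O=C1CCC(=O)N1I
Why: Electrophilic α-iodination of a β-alkoxy enone: C3 is the nucleophilic carbon of the enol ether, iodonium and acetate add across C3=C4, and Et3N removes AcOH again. The isomer with OMe anti to the acetyl group, (Z), is favoured by dipole and steric effects, and the geometry has no bearing on the constitution of later products.

Step 2
Reactants: 2 (3Z)-3-iodo-4-methoxybut-3-en-2-one; 3 dimethyl squarate (3,4-dimethoxycyclobut-3-ene-1,2-dione)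
Product: 5 4-hydroxy-2,3-dimethoxy-4-[(1E)-1-methoxy-3-oxobut-1-en-2-yl]cyclobut-2-en-1-one (racemic), via alkenylmagnesium chloride 4 (not isolated)
Conditions: iPrMgCl·LiCl (1.05 equiv), THF, −78 °C; cannulated into 3, THF, −78 °C; AcOH quench at −78 °C
Reagents that add atoms: isopropylmagnesium chloride–lithium chloride, CC(C)[Mg]Cl.[Li+].[Cl-] (gives the MgCl group of 4; none of its atoms stay in 5)
Why: Iodine–magnesium exchange, known for α-iodo-β-alkoxy-α,β-unsaturated carbonyl compounds, is fast at −78 °C because the carbanion is stabilised by the carbonyl group (allenolate character), so it should outrun attack on the vinylogous ester carbonyl. 4 then adds 1,2 to one of the two equivalent carbonyl groups of symmetric 3 (the standard organometallic addition to squarates) through a magnesium-chelated aldol-type transition state, and the cold acidic quench forestalls retro-addition. The carbinol stereocentre forms as a racemate and disappears in step 3.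

Step 3
Reactants: 5 4-hydroxy-2,3-dimethoxy-4-[(1E)-1-methoxy-3-oxobut-1-en-2-yl]cyclobut-2-en-1-one
Product: 8 1-(3,6-dihydroxy-2,4,5-trimethoxyphenyl)ethan-1-one, via dienylketene 6 (not isolated), via cyclohexadienone 7 (not isolated)
Conditions: degassed toluene (0.02 M), 110 °C, argon
Reagents that add atoms: none
Why: Heating opens the cyclobutenone by a conrotatory 4π electrocyclic reaction that breaks the C6–C8a bond (flavone numbering) and gives dienylketene 6. The selectivity needed is torquoselectivity: the hydroxyl group at C8a, a strong π-donor, turns outward, which leaves the inward path to the alkenyl group, so ketene carbon C6 and alkene terminus C5 end up cis on the new C8=C8a double bond. 6 closes ring A by a thermal disrotatory 6π electrocyclisation that forms the C5–C6 bond of a six-membered carbocycle and gives cyclohexadienone 7. The sp3 carbon C5 of 7 is the only new stereocentre and is erased at once by enolisation to the phenol; loss of methanol cannot compete because C4a bears no hydrogen. The closest known reaction type is the thermal ring expansion of squarate-derived 4-alkenyl- and 4-aryl-4-hydroxycyclobutenones to hydroquinones (Moore rearrangement). The bond forms at the methoxy-bearing, less nucleophilic end of a push–pull alkene with the methoxy group on the inner face; this is judged acceptable because closure of dienylketenes, even with doubly substituted termini, is intrinsically far faster than the ring opening that feeds it, and strain release plus aromatisation make it irreversible. No regiochemical choice exists, since each of the six ring atoms brings its own substituent: O6 emerges as free OH from the ketene carbonyl, the C8a oxygen as free OH from the carbinol, O7, O8 and O5 methylated, and C4a acetylated. Dilution and exclusion of oxygen keep the ketene from bimolecular capture and the hydroquinone from oxidation.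

Step 4
Reactants: 9 3-(benzyloxy)-4-methoxybenzoic acid
Product: 10 3-(benzyloxy)-4-methoxybenzoyl chloride
Conditions: (COCl)2, cat. DMF, CH2Cl2, 0 °C to rt
Reagents that add atoms: oxalyl chloride, O=C(Cl)C(=O)Cl
Why: Standard acid chloride formation through the Vilsmeier-type chloroiminium species; the benzyl and methyl ethers are inert.

Step 5
Reactants: 8 1-(3,6-dihydroxy-2,4,5-trimethoxyphenyl)ethan-1-one; 10 3-(benzyloxy)-4-methoxybenzoyl chloride
Product: 12 2-[3-(benzyloxy)-4-methoxyphenyl]-6-hydroxy-5,7,8-trimethoxy-4H-chromen-4-one, via diketone 11 (not isolated)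
Conditions: LiN(SiMe3)2 (4.5 equiv), THF, −78 to −10 °C; 10, −78 °C to rt; aq. HCl; crude 11, cat. H2SO4, AcOH, 95 °C
Reagents that add atoms: none
Why: Direct C-aroylation of a hydroxyacetophenone polyanion, the intermolecular counterpart of the Baker–Venkataraman rearrangement: both phenols and the methyl ketone are deprotonated, the enolate carbon is the most reactive site, and the fourth equivalent of base stores 11 as its enolate. Acid then closes ring C by attack of the C8a hydroxyl on the aroyl carbonyl and loss of water. Since O5 is methylated, no other ortho oxygen can compete and no Wessely–Moser scrambling is possible.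

Step 6
Reactants: 12 2-[3-(benzyloxy)-4-methoxyphenyl]-6-hydroxy-5,7,8-trimethoxy-4H-chromen-4-one
Product: 13 5,6-dihydroxy-2-(3-hydroxy-4-methoxyphenyl)-7,8-dimethoxy-4H-chromen-4-one (5,6,3'-trihydroxy-7,8,4'-trimethoxyflavone)
Conditions: BCl3 (4 equiv), pentamethylbenzene, CH2Cl2, −78 to 0 °C; aqueous work-up
Reagents that add atoms: none
Why: BCl3 binds between the C4 carbonyl oxygen and O5 in a six-membered chelate and chloride removes the peri methyl group (chelation-controlled demethylation, the most selective ether cleavage of flavones), helped by boron bound at O6. The benzyl ether ionises under the same conditions, and pentamethylbenzene takes up the benzyl cation so that ring B is not alkylated. The ethers at C7, C8 and C4' have no carbonyl partner and should survive at or below 0 °C.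

## Compound list

1 | (3E)-4-methoxybut-3-en-2-one | CO/C=C/C(C)=O | starting material
2 | (3Z)-3-iodo-4-methoxybut-3-en-2-one | CO/C=C(\I)C(C)=O | intermediate
3 | dimethyl squarate (3,4-dimethoxycyclobut-3-ene-1,2-dione) | COC1=C(OC)C(=O)C1=O | starting material
4 | chloro[(1Z)-1-methoxy-3-oxobut-1-en-2-yl]magnesium | CO/C=C(\[Mg]Cl)C(C)=O | intermediate
5 | 4-hydroxy-2,3-dimethoxy-4-[(1E)-1-methoxy-3-oxobut-1-en-2-yl]cyclobut-2-en-1-one (racemic) | CO/C=C(/C(C)=O)C1(O)C(OC)=C(OC)C1=O | intermediate
6 | (3Z,5E)-5-acetyl-4-hydroxy-2,3,6-trimethoxyhexa-1,3,5-trien-1-one | O=C=C(OC)/C(OC)=C(/O)\C(C(C)=O)=C/OC | intermediate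
7 | 5-acetyl-4-hydroxy-2,3,6-trimethoxycyclohexa-2,4-dien-1-one (racemic) | COC1C(=O)C(OC)=C(OC)C(O)=C1C(C)=O | intermediate
8 | 1-(3,6-dihydroxy-2,4,5-trimethoxyphenyl)ethan-1-one | CC(=O)c1c(O)c(OC)c(OC)c(O)c1OC | intermediate
9 | 3-(benzyloxy)-4-methoxybenzoic acid | COc1ccc(cc1OCc1ccccc1)C(=O)O | starting material
10 | 3-(benzyloxy)-4-methoxybenzoyl chloride | COc1ccc(cc1OCc1ccccc1)C(=O)Cl | intermediate
11 | 1-[3-(benzyloxy)-4-methoxyphenyl]-3-(3,6-dihydroxy-2,4,5-trimethoxyphenyl)propane-1,3-dione | COc1ccc(cc1OCc1ccccc1)C(=O)CC(=O)c1c(O)c(OC)c(OC)c(O)c1OC | intermediate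
12 | 2-[3-(benzyloxy)-4-methoxyphenyl]-6-hydroxy-5,7,8-trimethoxy-4H-chromen-4-one | COc1ccc(-c2cc(=O)c3c(OC)c(O)c(OC)c(OC)c3o2)cc1OCc1ccccc1 | intermediate
13 | 5,6-dihydroxy-2-(3-hydroxy-4-methoxyphenyl)-7,8-dimethoxy-4H-chromen-4-one | COc1ccc(-c2cc(=O)c3c(O)c(O)c(OC)c(OC)c3o2)cc1O | target

## Step count and least certain steps

Total step count: 6. Longest linear sequence: 5 (steps 1, 2, 3, 5, 6).

**Step 3 (key step).**
- Risk: the 6π closure may be slowed because it forms a bond at the electron-poor, methoxy-bearing end of a push–pull alkene with the methoxy group on the inner face. The ketene could then live long enough for bimolecular O-acylation or dimerisation. Thermal retro-addition of the aldol-type carbinol and air oxidation of the hydroquinone are further drains.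
- Fallback (from 3, back at 8): the oxygen at C5 is brought in after ring A is formed instead of before.
- 2-Ethynyl-2-methyl-1,3-dioxolane, deprotonated with nBuLi, would be added to 3 to give the alkynyl carbinol 4-hydroxy-2,3-dimethoxy-4-[(2-methyl-1,3-dioxolan-2-yl)ethynyl]cyclobut-2-en-1-one F1.
- Heating would convert F1 by a Moore cyclisation into the quinone 2,3-dimethoxy-5-(2-methyl-1,3-dioxolan-2-yl)cyclohexa-2,5-diene-1,4-dione F2.
- Mild aqueous acid would free the acetylquinone 5-acetyl-2,3-dimethoxycyclohexa-2,5-diene-1,4-dione F3. Its only unsubstituted ring carbon is activated by two carbonyl groups and should take up methanol (cat. ZnCl2) in a conjugate addition that ends, after enolisation, at 8.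

**Step 2.**
- Risk: proton transfer from the acetyl methyl group to the carbanion, attack of the Grignard reagent on the ketone, or conjugate addition–elimination at a methoxy-bearing carbon of 3 in place of carbonyl addition. Any of these would divert material, because the nucleophile is softer than the organolithiums usually added to squarates.
- Fallback (from 2, back at 5): the ketone is masked and a hard vinyllithium is used.
- TBSOTf/Et3N would convert 2 into the silyl dienol ether tert-butyl{[(3Z)-3-iodo-4-methoxybuta-1,3-dien-2-yl]oxy}dimethylsilane F4.
- Iodine–lithium exchange with tBuLi at −78 °C and addition to 3 would give 4-{(1E)-3-[(tert-butyldimethylsilyl)oxy]-1-methoxybuta-1,3-dien-2-yl}-4-hydroxy-2,3-dimethoxycyclobut-2-en-1-one F5.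
- Buffered aqueous hydrolysis of the silyl enol ether would return 5.

**Step 5.**
- Risk: O-aroylation of a phenoxide, above all the unchelated one at C6, may compete with C-aroylation of the enolate, and the electron-rich polyanion is sensitive to traces of oxygen.
- Fallback (from 8 and 10, back at 12): the stepwise Baker–Venkataraman route.
- Two equivalents of 10 in pyridine with DMAP would give the bis-ester 2-acetyl-3,5,6-trimethoxybenzene-1,4-diyl bis[3-(benzyloxy)-4-methoxybenzoate] F6.
- KOH in pyridine would move the ortho aroyl group to carbon and give 4-{3-[3-(benzyloxy)-4-methoxyphenyl]-3-oxopropanoyl}-5-hydroxy-2,3,6-trimethoxyphenyl 3-(benzyloxy)-4-methoxybenzoate F7.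
- Catalytic H2SO4 in AcOH would close ring C to 2-[3-(benzyloxy)-4-methoxyphenyl]-5,7,8-trimethoxy-4-oxo-4H-chromen-6-yl 3-(benzyloxy)-4-methoxybenzoate F8.
- K2CO3 in MeOH would remove the remaining ester to give 12.

**Step 6.**
- Risk: loss of further methyl groups may occur by neighbour assistance from boron bound at O6 (towards O7) or at the freed O3' (towards O4'). Debenzylation may be incomplete at the low temperature that protects these ethers.
- Fallback (from 12, back at 13): the two cleavages are separated.
- Hydrogenolysis (H2, Pd/C, EtOAc/MeOH) would first give 6-hydroxy-2-(3-hydroxy-4-methoxyphenyl)-5,7,8-trimethoxy-4H-chromen-4-one F9.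
- The peri ether alone would then be cleaved under chelation control with AlCl3 in MeCN, followed by dilute acid, to give 13.

## Further compounds

F1 | step 3 | 4-hydroxy-2,3-dimethoxy-4-[(2-methyl-1,3-dioxolan-2-yl)ethynyl]cyclobut-2-en-1-one | CC1(OCCO1)C#CC1(O)C(OC)=C(OC)C1=O
F2 | step 3 | 2,3-dimethoxy-5-(2-methyl-1,3-dioxolan-2-yl)cyclohexa-2,5-diene-1,4-dione | COC1=C(OC)C(=O)C(=CC1=O)C1(C)OCCO1
F3 | step 3 | 5-acetyl-2,3-dimethoxycyclohexa-2,5-diene-1,4-dione | COC1=C(OC)C(=O)C(C(C)=O)=CC1=O
F4 | step 2 | tert-butyl{[(3Z)-3-iodo-4-methoxybuta-1,3-dien-2-yl]oxy}dimethylsilane | CO/C=C(\I)C(=C)O[Si](C)(C)C(C)(C)C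
F5 | step 2 | 4-{(1E)-3-[(tert-butyldimethylsilyl)oxy]-1-methoxybuta-1,3-dien-2-yl}-4-hydroxy-2,3-dimethoxycyclobut-2-en-1-one | CO/C=C(/C(=C)O[Si](C)(C)C(C)(C)C)C1(O)C(OC)=C(OC)C1=O
F6 | step 5 | 2-acetyl-3,5,6-trimethoxybenzene-1,4-diyl bis[3-(benzyloxy)-4-methoxybenzoate] | CC(=O)c1c(OC)c(OC(=O)c2ccc(OC)c(OCc3ccccc3)c2)c(OC)c(OC)c1OC(=O)c1ccc(OC)c(OCc2ccccc2)c1
F7 | step 5 | 4-{3-[3-(benzyloxy)-4-methoxyphenyl]-3-oxopropanoyl}-5-hydroxy-2,3,6-trimethoxyphenyl 3-(benzyloxy)-4-methoxybenzoate | COc1ccc(cc1OCc1ccccc1)C(=O)CC(=O)c1c(O)c(OC)c(OC)c(OC(=O)c2ccc(OC)c(OCc3ccccc3)c2)c1OC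
F8 | step 5 | 2-[3-(benzyloxy)-4-methoxyphenyl]-5,7,8-trimethoxy-4-oxo-4H-chromen-6-yl 3-(benzyloxy)-4-methoxybenzoate | COc1ccc(-c2cc(=O)c3c(OC)c(OC(=O)c4ccc(OC)c(OCc5ccccc5)c4)c(OC)c(OC)c3o2)cc1OCc1ccccc1
F9 | step 6 | 6-hydroxy-2-(3-hydroxy-4-methoxyphenyl)-5,7,8-trimethoxy-4H-chromen-4-one | COc1ccc(-c2cc(=O)c3c(OC)c(O)c(OC)c(OC)c3o2)cc1O
A1 | alternative 1 | (2E)-3-[3-(benzyloxy)-4-methoxyphenyl]-1-(2-hydroxy-3,4,5,6-tetramethoxyphenyl)prop-2-en-1-one | COc1ccc(/C=C/C(=O)c2c(O)c(OC)c(OC)c(OC)c2OC)cc1OCc1ccccc1
A2 | alternative 1 | 2-[3-(benzyloxy)-4-methoxyphenyl]-5,6,7,8-tetramethoxy-4H-chromen-4-one | COc1ccc(-c2cc(=O)c3c(OC)c(OC)c(OC)c(OC)c3o2)cc1OCc1ccccc1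
A3 | alternative 2 | 2-[3-(benzyloxy)-4-methoxyphenyl]-4H-pyran-4-one | O=c1ccoc(-c2ccc(OC)c(OCc3ccccc3)c2)c1
A4 | alternative 2 | 4-{6-[3-(benzyloxy)-4-methoxyphenyl]-4-oxo-4H-pyran-2-yl}-2,3,4-trimethoxycyclobut-2-en-1-one | COC1=C(OC)C(OC)(C1=O)c1cc(=O)cc(o1)-c1ccc(OC)c(OCc2ccccc2)c1
A5 | alternative 2 | 2-[3-(benzyloxy)-4-methoxyphenyl]-5-hydroxy-6,7,8-trimethoxy-4H-chromen-4-one | COc1ccc(-c2cc(=O)c3c(O)c(OC)c(OC)c(OC)c3o2)cc1OCc1ccccc1
A6 | alternative 3 | 3,4-bis(benzyloxy)-5,6-dimethoxy-2-(trimethylsilyl)phenyl trifluoromethanesulfonate | COc1c(OC)c(OCc2ccccc2)c(OCc2ccccc2)c([Si](C)(C)C)c1OS(=O)(=O)C(F)(F)F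
A7 | alternative 3 | 3,4-bis(benzyloxy)-5,6-dimethoxybenzyne | COC1=C(OC)C(OCc2ccccc2)=C(OCc2ccccc2)C#C1
A8 | alternative 3 | 6-[3-(benzyloxy)-4-methoxyphenyl]-2,2-dimethyl-4H-1,3-dioxin-4-one | CC1(C)OC(=O)C=C(O1)c1ccc(OC)c(OCc2ccccc2)c1
A9 | alternative 3 | 3-[3-(benzyloxy)-4-methoxyphenyl]-3-oxoprop-1-en-1-one | COc1ccc(cc1OCc1ccccc1)C(=O)C=C=O
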